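## Retrosynthetic overview

1. Target 30 comes from the saturated keto-lactone 27 by a final Saegusa desaturation; the trans-fused γ-lactone and the C4 ketone come from hydroxy ester/dioxolane 25.
2. The 4-methylpyranone comes from a 4-hydroxypyranone (triflate, Suzuki methylation). The key C–C bond, pyranone C3 to the CH2CH2 link, is made by an intermolecular aldol (Knoevenagel-type) condensation with in situ reduction between aldehyde 15 and 4-hydroxy-6-(furan-3-yl)pyranone 20.
3. Pyranone 20 comes from Claisen-type acylation of a dioxinone dienolate with furan-3-carbonyl chloride, then acylketene ring closure.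
4. Aldehyde 15 comes from ozonolysis of the silyl enol ether of bicyclic α-ketol 10; its cyclopentanone ring is a sacrificial template that supplies both the ester carbon and the CH2CHO arm.
5. Ketol 10 (both stereocentres) comes from an NHC-catalysed desymmetrising crossed benzoin of dione 9, made from cyclohexane-1,3-dione. Ring order: cyclohexane (bought) → template cyclopentanone (step 6, cleaved in step 9) → pyranone (step 12) → γ-lactone (step 17) → enone (step 18).

The enantiomer of the aminoindanol-derived triazolium salt used is the one that gives (3aR,7aR)-10; both enantiomers are equally available, and the first run shows the sense.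

## Route

Step 1
Reactants: 1 cyclohexane-1,3-dione; 2 allyl bromide
Product: 3 2-(prop-2-en-1-yl)cyclohexane-1,3-dione
Conditions: KOH, Cu powder (cat.), H2O, 0 °C → rt
Reagents that add atoms: none
Why: C-alkylation of the soft dione enolate by an allylic halide in water (enolate allylation) gives the 2-allyl dione with little O-alkylation.

Step 2
Reactants: 3 2-(prop-2-en-1-yl)cyclohexane-1,3-dione; 4 formaldehyde
Product: 5 2-(hydroxymethyl)-2-(prop-2-en-1-yl)cyclohexane-1,3-dione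
Conditions: 37% aq. CH2O (3 equiv), Et3N (5 mol%), THF/H2O, 0 °C → rt
Reagents that add atoms: none
Why: Intermolecular aldol addition (hydroxymethylation) of the dione enolate to formaldehyde creates the quaternary carbon; the adduct cannot enolise, so it neither dehydrates nor takes up a second dione.

Step 3
Reactants: 5 2-(hydroxymethyl)-2-(prop-2-en-1-yl)cyclohexane-1,3-dione
Product: 6 2-{[tert-butyl(dimethyl)silyl]oxymethyl}-2-(prop-2-en-1-yl)cyclohexane-1,3-dione
Conditions: TBSCl, imidazole, DMF, 0 °C → rt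
Reagents that add atoms: tert-butyldimethylsilyl chloride, CC(C)(C)[Si](C)(C)Cl
Why: Silylation of the primary alcohol blocks retro-aldol loss of formaldehyde in the later basic steps.

Step 4
Reactants: 6 2-{[tert-butyl(dimethyl)silyl]oxymethyl}-2-(prop-2-en-1-yl)cyclohexane-1,3-dione
Product: 8 2-{[tert-butyl(dimethyl)silyl]oxymethyl}-2-(3-hydroxypropyl)cyclohexane-1,3-dione, via catechol boronate 7 (not isolated)
Conditions: catecholborane, RhCl(PPh3)3 (2 mol%), THF, rt; then 30% H2O2, pH 7 phosphate buffer, 0 °C → rt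
Reagents that add atoms: hydrogen peroxide, OO
Why: Rh-catalysed hydroboration is anti-Markovnikov and much faster than carbonyl reduction, and buffered peroxide oxidation of the boronate spares the retro-Claisen-prone 2,2-disubstituted dione.

Step 5
Reactants: 8 2-{[tert-butyl(dimethyl)silyl]oxymethyl}-2-(3-hydroxypropyl)cyclohexane-1,3-dione
Product: 9 3-(1-{[tert-butyl(dimethyl)silyl]oxymethyl}-2,6-dioxocyclohexyl)propanal
Conditions: Dess–Martin periodinane, CH2Cl2, rt
Reagents that add atoms: none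
Why: Dess–Martin oxidation of the primary alcohol stops at the aldehyde and leaves the ketones and silyl ether alone.

Step 6
Reactants: 9 3-(1-{[tert-butyl(dimethyl)silyl]oxymethyl}-2,6-dioxocyclohexyl)propanal
Product: 10 (3aR,7aR)-3a-{[tert-butyl(dimethyl)silyl]oxymethyl}-7a-hydroxyhexahydro-1H-indene-1,4(2H)-dione
Conditions: N-C6F5 cis-aminoindanol-derived triazolium BF4 (10 mol%, its enantiomer chosen for the (3aR,7aR) ketol), Et3N (10 mol%), PhMe, rt
Reagents that add atoms: none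
Why: NHC-catalysed intramolecular crossed aldehyde–ketone benzoin desymmetrises the dione: the five-membered ring can only close cis, which puts the new OH cis to CH2OTBS and the acyl carbon cis to the tether, and the chiral carbene selects the enantiotopic carbonyl to give the (3aR,7aR) ketol.

Step 7
Reactants: 10 (3aR,7aR)-3a-{[tert-butyl(dimethyl)silyl]oxymethyl}-7a-hydroxyhexahydro-1H-indene-1,4(2H)-dione
Product: 11 (3aR,7aR)-3a-{[tert-butyl(dimethyl)silyl]oxymethyl}-4,4-(ethylenedioxy)-7a-hydroxyoctahydro-1H-inden-1-one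
Conditions: (TMSOCH2)2 (1.5 equiv), TMSOTf (5 mol%), CH2Cl2, −78 → −20 °C; pyridine quench, dilute citric acid wash
Reagents that add atoms: 1,2-bis(trimethylsilyloxy)ethane, C[Si](C)(C)OCCO[Si](C)(C)C
Why: Noyori ketalisation runs through an oxocarbenium ion, which forms readily at the cyclohexanone but is disfavoured at the α-hydroxy cyclopentanone (inductive destabilisation, ring strain), so only C4 is masked.

Step 8
Reactants: 11 (3aR,7aR)-3a-{[tert-butyl(dimethyl)silyl]oxymethyl}-4,4-(ethylenedioxy)-7a-hydroxyoctahydro-1H-inden-1-one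
Product: 12 C1=C2 triethylsilyl enol ether and 7a-O-triethylsilyl ether of 11, (3aR,7aR)
Conditions: TESOTf (2.5 equiv), Et3N (4 equiv), CH2Cl2, −78 → 0 °C
Reagents that add atoms: triethylsilyl trifluoromethanesulfonate, CC[Si](CC)(CC)OS(=O)(=O)C(F)(F)F
Why: Soft enolisation and silylation: the remaining ketone has α-hydrogens only at C2, so a single silyl enol ether forms while the tertiary alcohol is capped.

Step 9
Reactants: 12 C1=C2 triethylsilyl enol ether and 7a-O-triethylsilyl ether of 11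
Product: 14 (6R,7R)-6-{[tert-butyl(dimethyl)silyl]oxymethyl}-6-(2-oxoethyl)-7-(triethylsilyloxy)-1,4-dioxaspiro[4.5]decane-7-carboxylic acid, via triethylsilyl ester aldehyde 13 (not isolated)
Conditions: O3, CH2Cl2, −78 °C (Sudan III end point); Me2S, −78 °C → rt; aq. citric acid work-up
Reagents that add atoms: ozone, [O-][O+]=O
Why: Ozonolysis of the electron-rich silyl enol ether cleaves C1=C2 so that C1 becomes a silyl ester (hydrolysed on work-up) and C2 the aldehyde; the ketal has no acetal C–H and the two quaternary stereocentres are not involved.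

Step 10
Reactants: 14 (6R,7R)-6-{[tert-butyl(dimethyl)silyl]oxymethyl}-6-(2-oxoethyl)-7-(triethylsilyloxy)-1,4-dioxaspiro[4.5]decane-7-carboxylic acid
Product: 15 methyl (6R,7R)-6-{[tert-butyl(dimethyl)silyl]oxymethyl}-6-(2-oxoethyl)-7-(triethylsilyloxy)-1,4-dioxaspiro[4.5]decane-7-carboxylate
Conditions: TMSCHN2, PhMe/MeOH (4:1), 0 °C
Reagents that add atoms: (trimethylsilyl)diazomethane, C[Si](C)(C)C=[N+]=[N-]
Why: Methyl esterification with TMS-diazomethane is selective for the carboxylic acid in the presence of the aldehyde.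

Step 11
Reactants: 16 2,2,6-trimethyl-4H-1,3-dioxin-4-one; 17 furan-3-carbonyl chloride
Product: 18 6-[2-(furan-3-yl)-2-oxoethyl]-2,2-dimethyl-4H-1,3-dioxin-4-one
Conditions: 16 (2.0 equiv), LiHMDS (2.1 equiv), THF, −78 °C; then 17 (1.0 equiv), −78 → −20 °C
Reagents that add atoms: none
Why: Claisen-type C-acylation of the lithium dienolate at its γ-carbon by the acid chloride; the second equivalent of dienolate takes up the acidic proton of the β-keto product.

Step 12
Reactants: 18 6-[2-(furan-3-yl)-2-oxoethyl]-2,2-dimethyl-4H-1,3-dioxin-4-one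
Product: 20 6-(furan-3-yl)-4-hydroxy-2H-pyran-2-one, via acylketene 19 (not isolated)
Conditions: PhMe, 110 °C, 1 h
Reagents that add atoms: none
Why: Thermal retro-[4+2] loss of acetone gives the acylketene, which is trapped by the enol oxygen of the furyl ketone in a six-ring closure to the 4-hydroxy-2-pyranone.

Step 13
Reactants: 15 methyl (6R,7R)-6-{[tert-butyl(dimethyl)silyl]oxymethyl}-6-(2-oxoethyl)-7-(triethylsilyloxy)-1,4-dioxaspiro[4.5]decane-7-carboxylate; 20 6-(furan-3-yl)-4-hydroxy-2H-pyran-2-one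
Product: 22 methyl (6R,7R)-6-{[tert-butyl(dimethyl)silyl]oxymethyl}-6-{2-[6-(furan-3-yl)-4-hydroxy-2-oxo-2H-pyran-3-yl]ethyl}-7-(triethylsilyloxy)-1,4-dioxaspiro[4.5]decane-7-carboxylate, via alkylidene pyrandione 21 (not isolated)
Conditions: L-proline (20 mol%), Hantzsch ester (1.1 equiv), EtOH/CH2Cl2 (1:1), rt
Reagents that add atoms: none
Why: Proline-mediated intermolecular aldol (Knoevenagel) condensation of the aldehyde with the nucleophilic C3 of the 4-hydroxypyranone joins the two halves; the alkylidene-1,3-dicarbonyl is reduced at once by the Hantzsch ester (transfer hydrogenation), which stops bis-adduct formation and touches no stereocentre.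

Step 14
Reactants: 22 methyl (6R,7R)-6-{[tert-butyl(dimethyl)silyl]oxymethyl}-6-{2-[6-(furan-3-yl)-4-hydroxy-2-oxo-2H-pyran-3-yl]ethyl}-7-(triethylsilyloxy)-1,4-dioxaspiro[4.5]decane-7-carboxylate
Product: 23 the 4-trifluoromethanesulfonyloxy-pyranone analogue of 22, (6R,7R)
Conditions: PhNTf2 (1.2 equiv), Et3N (2 equiv), CH2Cl2, 0 °C → rt
Reagents that add atoms: N-phenylbis(trifluoromethanesulfonimide), O=S(=O)(N(c1ccccc1)S(=O)(=O)C(F)(F)F)C(F)(F)F
Why: O-sulfonylation of the acidic pyranone enol gives the vinylogous ester triflate; the silyl ethers, ester and ketal are inert.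

Step 15
Reactants: 23 the 4-trifluoromethanesulfonyloxy-pyranone analogue of 22
Product: 24 methyl (6R,7R)-6-{[tert-butyl(dimethyl)silyl]oxymethyl}-6-{2-[6-(furan-3-yl)-4-methyl-2-oxo-2H-pyran-3-yl]ethyl}-7-(triethylsilyloxy)-1,4-dioxaspiro[4.5]decane-7-carboxylate
Conditions: trimethylboroxine, Pd(dppf)Cl2 (5 mol%), K3PO4, 1,4-dioxane, 90 °C
Reagents that add atoms: trimethylboroxine, CB1OB(C)OB(C)O1
Why: Suzuki–Miyaura methylation of the electron-poor enol triflate installs the C4 methyl under conditions that the ester, silyl ethers, ketal and furan tolerate.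

Step 16
Reactants: 24 methyl (6R,7R)-6-{[tert-butyl(dimethyl)silyl]oxymethyl}-6-{2-[6-(furan-3-yl)-4-methyl-2-oxo-2H-pyran-3-yl]ethyl}-7-(triethylsilyloxy)-1,4-dioxaspiro[4.5]decane-7-carboxylate
Product: 25 methyl (6R,7R)-6-{2-[6-(furan-3-yl)-4-methyl-2-oxo-2H-pyran-3-yl]ethyl}-7-hydroxy-6-(hydroxymethyl)-1,4-dioxaspiro[4.5]decane-7-carboxylate
Conditions: HF·pyridine, THF/pyridine, 0 °C → rt
Reagents that add atoms: none
Why: Fluoride-mediated desilylation removes the primary TBS and tertiary TES ethers without touching the ketal, ester, pyranone or furan.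

Step 17
Reactants: 25 methyl (6R,7R)-6-{2-[6-(furan-3-yl)-4-methyl-2-oxo-2H-pyran-3-yl]ethyl}-7-hydroxy-6-(hydroxymethyl)-1,4-dioxaspiro[4.5]decane-7-carboxylate
Product: 27 (3aR,7aR)-3a-{2-[6-(furan-3-yl)-4-methyl-2-oxo-2H-pyran-3-yl]ethyl}-7a-hydroxyhexahydro-2-benzofuran-1,4-dione, via lactone ketal 26 (not isolated)
Conditions: CSA (10 mol%), PhMe, 4 Å MS, 60 °C; then 2 M aq. HCl/THF (1:3), rt
Reagents that add atoms: water, O
Why: Acid-catalysed intramolecular transesterification closes the trans-fused γ-lactone from the trans-disposed CH2OH and CO2Me (Thorpe–Ingold assistance) while C4 is still a ketal, so no retro-aldol-prone β-hydroxy ketone is present; ketal hydrolysis then unmasks the ketone.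

Step 18
Reactants: 27 (3aR,7aR)-3a-{2-[6-(furan-3-yl)-4-methyl-2-oxo-2H-pyran-3-yl]ethyl}-7a-hydroxyhexahydro-2-benzofuran-1,4-dione
Product: 30 (3aR,7aR)-3a-{2-[6-(furan-3-yl)-4-methyl-2-oxo-2H-pyran-3-yl]ethyl}-7a-hydroxy-3,3a,7,7a-tetrahydro-2-benzofuran-1,4-dione (CNP0550188.1), via bis-TMS enol ether 28 (not isolated), via O-TMS enone 29 (not isolated)
Conditions: TMSOTf (2.5 equiv), Et3N (4 equiv), CH2Cl2, 0 °C; then Pd(OAc)2 (1.1 equiv), MeCN, rt; then 1 M HCl/THF, 0 °C
Reagents that add atoms: none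
Why: Saegusa–Ito oxidation: the ketone can enolise only towards C5 because C3a is quaternary, so Pd(II)-mediated dehydrosilylation gives the C5=C6 enone, and the transient tertiary TMS ether is cleaved in the acidic work-up; both stereocentres are untouched.

## Compound list

1 | cyclohexane-1,3-dione | O=C1CCCC(=O)C1 | starting material
2 | allyl bromide | C=CCBr | starting material
3 | 2-(prop-2-en-1-yl)cyclohexane-1,3-dione | C=CCC1C(=O)CCCC1=O | intermediate
4 | formaldehyde (37% aqueous) | C=O | starting material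
5 | 2-(hydroxymethyl)-2-(prop-2-en-1-yl)cyclohexane-1,3-dione | C=CCC1(CO)C(=O)CCCC1=O | intermediate
6 | 2-{[tert-butyl(dimethyl)silyl]oxymethyl}-2-(prop-2-en-1-yl)cyclohexane-1,3-dione | C=CCC1(CO[Si](C)(C)C(C)(C)C)C(=O)CCCC1=O | intermediate
7 | 2-[3-(1,3,2-benzodioxaborol-2-yl)propyl]-2-{[tert-butyl(dimethyl)silyl]oxymethyl}cyclohexane-1,3-dione (not isolated) | O=C1CCCC(=O)C1(CCCB2Oc3ccccc3O2)CO[Si](C)(C)C(C)(C)C | intermediate
8 | 2-{[tert-butyl(dimethyl)silyl]oxymethyl}-2-(3-hydroxypropyl)cyclohexane-1,3-dione | O=C1CCCC(=O)C1(CCCO)CO[Si](C)(C)C(C)(C)C | intermediate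
9 | 3-(1-{[tert-butyl(dimethyl)silyl]oxymethyl}-2,6-dioxocyclohexyl)propanal | O=CCCC1(CO[Si](C)(C)C(C)(C)C)C(=O)CCCC1=O | intermediate
10 | (3aR,7aR)-3a-{[tert-butyl(dimethyl)silyl]oxymethyl}-7a-hydroxyhexahydro-1H-indene-1,4(2H)-dione (cis-fused; OH cis to CH2OTBS) | O=C1CC[C@]2(CO[Si](C)(C)C(C)(C)C)C(=O)CCC[C@]12O | intermediate
11 | (3aR,7aR)-3a-{[tert-butyl(dimethyl)silyl]oxymethyl}-4,4-(ethylenedioxy)-7a-hydroxyoctahydro-1H-inden-1-one | O=C1CC[C@]2(CO[Si](C)(C)C(C)(C)C)C3(OCCO3)CCC[C@]12O | intermediate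
12 | (3aR,7aR) C1=C2 triethylsilyl enol ether and 7a-O-triethylsilyl ether of 11 | CC[Si](CC)(CC)OC1=CC[C@]2(CO[Si](C)(C)C(C)(C)C)C3(OCCO3)CCC[C@]12O[Si](CC)(CC)CC | intermediate
13 | triethylsilyl (6R,7R)-6-{[tert-butyl(dimethyl)silyl]oxymethyl}-6-(2-oxoethyl)-7-(triethylsilyloxy)-1,4-dioxaspiro[4.5]decane-7-carboxylate (not isolated) | O=CC[C@]1(CO[Si](C)(C)C(C)(C)C)C2(OCCO2)CCC[C@]1(O[Si](CC)(CC)CC)C(=O)O[Si](CC)(CC)CC | intermediate
14 | (6R,7R)-6-{[tert-butyl(dimethyl)silyl]oxymethyl}-6-(2-oxoethyl)-7-(triethylsilyloxy)-1,4-dioxaspiro[4.5]decane-7-carboxylic acid | O=CC[C@]1(CO[Si](C)(C)C(C)(C)C)C2(OCCO2)CCC[C@]1(O[Si](CC)(CC)CC)C(=O)O | intermediate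
15 | methyl (6R,7R)-6-{[tert-butyl(dimethyl)silyl]oxymethyl}-6-(2-oxoethyl)-7-(triethylsilyloxy)-1,4-dioxaspiro[4.5]decane-7-carboxylate | O=CC[C@]1(CO[Si](C)(C)C(C)(C)C)C2(OCCO2)CCC[C@]1(O[Si](CC)(CC)CC)C(=O)OC | intermediate
16 | 2,2,6-trimethyl-4H-1,3-dioxin-4-one | CC1=CC(=O)OC(C)(C)O1 | starting material
17 | furan-3-carbonyl chloride | O=C(Cl)c1ccoc1 | starting material
18 | 6-[2-(furan-3-yl)-2-oxoethyl]-2,2-dimethyl-4H-1,3-dioxin-4-one | CC1(C)OC(=O)C=C(CC(=O)c2ccoc2)O1 | intermediate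
19 | 5-(furan-3-yl)-3,5-dioxopent-1-en-1-one, the acylketene (not isolated) | O=C=CC(=O)CC(=O)c1ccoc1 | intermediate
20 | 6-(furan-3-yl)-4-hydroxy-2H-pyran-2-one | O=c1cc(O)cc(-c2ccoc2)o1 | intermediate
21 | methyl (6R,7R)-6-{[tert-butyl(dimethyl)silyl]oxymethyl}-6-{2-[6-(furan-3-yl)-2,4-dioxo-2H-pyran-3(4H)-ylidene]ethyl}-7-(triethylsilyloxy)-1,4-dioxaspiro[4.5]decane-7-carboxylate (not isolated) | O=C1OC(-c2ccoc2)=CC(=O)C1=CC[C@]1(CO[Si](C)(C)C(C)(C)C)C2(OCCO2)CCC[C@]1(O[Si](CC)(CC)CC)C(=O)OC | intermediate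
22 | methyl (6R,7R)-6-{[tert-butyl(dimethyl)silyl]oxymethyl}-6-{2-[6-(furan-3-yl)-4-hydroxy-2-oxo-2H-pyran-3-yl]ethyl}-7-(triethylsilyloxy)-1,4-dioxaspiro[4.5]decane-7-carboxylate | O=c1oc(-c2ccoc2)cc(O)c1CC[C@]1(CO[Si](C)(C)C(C)(C)C)C2(OCCO2)CCC[C@]1(O[Si](CC)(CC)CC)C(=O)OC | intermediate
23 | methyl (6R,7R)-6-{[tert-butyl(dimethyl)silyl]oxymethyl}-6-{2-[6-(furan-3-yl)-2-oxo-4-(trifluoromethanesulfonyloxy)-2H-pyran-3-yl]ethyl}-7-(triethylsilyloxy)-1,4-dioxaspiro[4.5]decane-7-carboxylate | O=c1oc(-c2ccoc2)cc(OS(=O)(=O)C(F)(F)F)c1CC[C@]1(CO[Si](C)(C)C(C)(C)C)C2(OCCO2)CCC[C@]1(O[Si](CC)(CC)CC)C(=O)OC | intermediate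
24 | methyl (6R,7R)-6-{[tert-butyl(dimethyl)silyl]oxymethyl}-6-{2-[6-(furan-3-yl)-4-methyl-2-oxo-2H-pyran-3-yl]ethyl}-7-(triethylsilyloxy)-1,4-dioxaspiro[4.5]decane-7-carboxylate | Cc1cc(-c2ccoc2)oc(=O)c1CC[C@]1(CO[Si](C)(C)C(C)(C)C)C2(OCCO2)CCC[C@]1(O[Si](CC)(CC)CC)C(=O)OC | intermediate
25 | methyl (6R,7R)-6-{2-[6-(furan-3-yl)-4-methyl-2-oxo-2H-pyran-3-yl]ethyl}-7-hydroxy-6-(hydroxymethyl)-1,4-dioxaspiro[4.5]decane-7-carboxylate | Cc1cc(-c2ccoc2)oc(=O)c1CC[C@]1(CO)C2(OCCO2)CCC[C@]1(O)C(=O)OC | intermediate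
26 | (3aR,7aR)-3a-{2-[6-(furan-3-yl)-4-methyl-2-oxo-2H-pyran-3-yl]ethyl}-7a-hydroxyhexahydro-2-benzofuran-1,4-dione 4-(ethylene ketal), trans-fused lactone (not isolated) | Cc1cc(-c2ccoc2)oc(=O)c1CC[C@@]12COC(=O)[C@@]1(O)CCCC23OCCO3 | intermediate
27 | (3aR,7aR)-3a-{2-[6-(furan-3-yl)-4-methyl-2-oxo-2H-pyran-3-yl]ethyl}-7a-hydroxyhexahydro-2-benzofuran-1,4-dione | Cc1cc(-c2ccoc2)oc(=O)c1CC[C@@]12COC(=O)[C@@]1(O)CCCC2=O | intermediate
28 | (3aS,7aR) C4=C5 trimethylsilyl enol ether and 7a-O-trimethylsilyl ether of 27 (same spatial arrangement as 27; not isolated) | Cc1cc(-c2ccoc2)oc(=O)c1CC[C@@]12COC(=O)[C@@]1(O[Si](C)(C)C)CCC=C2O[Si](C)(C)C | intermediate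
29 | (3aR,7aR) 7a-O-trimethylsilyl ether of 30 (not isolated) | Cc1cc(-c2ccoc2)oc(=O)c1CC[C@@]12COC(=O)[C@@]1(O[Si](C)(C)C)CC=CC2=O | intermediate
30 | (3aR,7aR)-3a-{2-[6-(furan-3-yl)-4-methyl-2-oxo-2H-pyran-3-yl]ethyl}-7a-hydroxy-3,3a,7,7a-tetrahydro-2-benzofuran-1,4-dione (CNP0550188.1) | Cc1cc(-c2ccoc2)oc(=O)c1CC[C@@]12COC(=O)[C@@]1(O)CC=CC2=O | target

## Step count and risks

Total step count: 18. Longest linear sequence: 16 steps (steps 1–10, then 13–18); the pyranone branch is steps 11–12.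

**Step 6 (asymmetric benzoin).** The bulky CH2OTBS group is untested in this desymmetrisation and the enantiomeric ratio may be poor. The fallback sets out from 6 and comes back at 10. A ketoreductase panel (NADPH, glucose/GDH), or CBS-catalysed borane reduction, reduces one enantiotopic ketone of 6 to (2S,3S)-2-{[tert-butyl(dimethyl)silyl]oxymethyl}-3-hydroxy-2-(prop-2-en-1-yl)cyclohexan-1-one F1, fixing the quaternary centre early. TESOTf/2,6-lutidine gives its triethylsilyl ether F2. The hydroboration–oxidation of step 4 gives the 3-hydroxypropyl ketone F3, and Dess–Martin oxidation gives the aldehyde F4. An achiral triazolium carbene (DBU, THF) then closes onto the only remaining ketone, cis by ring constraint, to the 4-silyloxy ketol F5. PPTS/MeOH removes the secondary TES group to give the 4,7a-diol F6, and Dess–Martin oxidation of its secondary alcohol returns 10.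

**Step 17 (trans-lactone closure).** Acid-catalysed transesterification of the hindered tertiary methyl ester by a neopentyl alcohol into a trans-fused ring may stall. The fallback sets out from 25 and comes back at 26. Me3SnOH (1,2-dichloroethane, 70 °C) hydrolyses the methyl ester to the dihydroxy acid F7. The acid is then activated with 2-chloro-1-methylpyridinium iodide/Et3N (CH2Cl2, high dilution) so that the primary alcohol closes the ring by acylation, giving lactone ketal 26, now isolated. The HCl/THF stage of step 17 then gives 27.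

**Step 18 (late desaturation).** Pd(II) may attack the furan or the oxidation may be incomplete. The fallback sets out from 27 and comes back at 29. The bis-TMS enol ether 28 is made as in step 18 and treated with PhSeCl (CH2Cl2, −78 °C) to give the 5-phenylselanyl ketone F8 (C5 epimers). H2O2/pyridine (0 °C) oxidises it to the selenoxide F9, which undergoes syn-elimination to O-TMS enone 29. The acidic work-up of step 18 then gives 30.

## Further compounds

F1 | step 6 | (2S,3S)-2-{[tert-butyl(dimethyl)silyl]oxymethyl}-3-hydroxy-2-(prop-2-en-1-yl)cyclohexan-1-one | C=CC[C@]1(CO[Si](C)(C)C(C)(C)C)[C@@H](O)CCCC1=O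
F2 | step 6 | (2S,3S)-2-{[tert-butyl(dimethyl)silyl]oxymethyl}-2-(prop-2-en-1-yl)-3-(triethylsilyloxy)cyclohexan-1-one | C=CC[C@]1(CO[Si](C)(C)C(C)(C)C)[C@@H](O[Si](CC)(CC)CC)CCCC1=O
F3 | step 6 | (2S,3S)-2-{[tert-butyl(dimethyl)silyl]oxymethyl}-2-(3-hydroxypropyl)-3-(triethylsilyloxy)cyclohexan-1-one | OCCC[C@]1(CO[Si](C)(C)C(C)(C)C)[C@@H](O[Si](CC)(CC)CC)CCCC1=O
F4 | step 6 | 3-[(1S,2S)-1-{[tert-butyl(dimethyl)silyl]oxymethyl}-6-oxo-2-(triethylsilyloxy)cyclohexyl]propanal | O=CCC[C@]1(CO[Si](C)(C)C(C)(C)C)[C@@H](O[Si](CC)(CC)CC)CCCC1=O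
F5 | step 6 | (3aS,4S,7aR)-3a-{[tert-butyl(dimethyl)silyl]oxymethyl}-7a-hydroxy-4-(triethylsilyloxy)octahydro-1H-inden-1-one | O=C1CC[C@]2(CO[Si](C)(C)C(C)(C)C)[C@@H](O[Si](CC)(CC)CC)CCC[C@]12O
F6 | step 6 | (3aS,4S,7aR)-3a-{[tert-butyl(dimethyl)silyl]oxymethyl}-4,7a-dihydroxyoctahydro-1H-inden-1-one | O=C1CC[C@]2(CO[Si](C)(C)C(C)(C)C)[C@@H](O)CCC[C@]12O
F7 | step 17 | (6R,7R)-6-{2-[6-(furan-3-yl)-4-methyl-2-oxo-2H-pyran-3-yl]ethyl}-7-hydroxy-6-(hydroxymethyl)-1,4-dioxaspiro[4.5]decane-7-carboxylic acid | Cc1cc(-c2ccoc2)oc(=O)c1CC[C@]1(CO)C2(OCCO2)CCC[C@]1(O)C(=O)O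
F8 | step 18 | 5-(phenylselanyl) derivative of the 7a-O-trimethylsilyl ether of 27 (C5 epimers) | Cc1cc(-c2ccoc2)oc(=O)c1CC[C@@]12COC(=O)[C@@]1(O[Si](C)(C)C)CCC([Se]c3ccccc3)C2=O
F9 | step 18 | selenoxide of F8 | Cc1cc(-c2ccoc2)oc(=O)c1CC[C@@]12COC(=O)[C@@]1(O[Si](C)(C)C)CCC([Se](=O)c3ccccc3)C2=O
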